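The clock stops at 20 h: what counts is the flask's excess of right-handed substrate among what is left up to then, and two earlier runs, differing in added ligand, show how that excess moves.

the same everywhere: left-handed substrate 0.12 M; right-handed substrate 0.12 M; free catalyst 0.2 mol%; impurity 41 µM
- south-west: partner 0.80 equiv; added ligand 0.14 mM; run made earlier
- south: partner 0.80 equiv; added ligand 0.56 mM; run made earlier
- flask: partner 0.800 equiv; added ligand 0.28 mM; time 20 h

| run | time / h | right-handed substrate / % | left-handed substrate / % |
|---|---|---|---|
| south-west | 2.00 | 47.1 | 40.4 |
| south-west | 4.00 | 42.1 | 35.9 |
| south-west | 6.00 | 41.6 | 31.4 |
| south-west | 12.0 | 39.5 | 27.5 |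
| south-west | 25.0 | 37.2 | 26.4 |
| south | 2.00 | 45.7 | 41.4 |
| south | 4.00 | 45.6 | 39.4 |
| south | 6.00 | 42.4 | 33.5 |
| south | 12.0 | 41.2 | 32.8 |
| south | 25.0 | 40.5 | 28.8 |

(standard deviation of a reading: 1 percentage point)

1. whether the excess of right-handed substrate over left-handed substrate among what is left of the two reaches 95% by 20 h (yes / no)
2. the highest excess of right-handed substrate over left-handed substrate among what is left of the two up to 20 h

- free catalyst is single-handed; left-handed substrate and right-handed substrate are mirror images of each other, charged as a racemate, each of them at the stated concentration
- the numbers in the tables scatter by 1 percentage point (one standard deviation)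
- steps under discussion: partner + free catalyst + left-handed substrate -> free catalyst + left-handed product; partner + free catalyst -> spent catalyst B; partner + free catalyst + right-handed substrate -> free catalyst + right-handed product; free catalyst + impurity -> spent catalyst A; free catalyst + added ligand <-> idle complex

Each substrate meets the same partner and free catalyst in its step, so their shared fate cancels when the two are compared. Column against column, the last rows give a ratio of logarithms: 2.16 in the south-west run and 2.62 in the south run, with mean 2.39. This reading is s, the selectivity factor: the logarithm of the fraction of its own charge left of the left-handed substrate, over the same for the right-handed substrate.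

Down the right-handed column, the south-west run loses 2.3 percentage points between 12.0 h and 25.0 h, so the last rows serve as an estimate for the flask at 20 h. The flask's ligand is twice the south-west level and half the south level, so this reckoning takes the mean of those two readings: a fraction f = 77.7% of the right-handed charge left. With s frozen, the excess is (f − f^s)/(f + f^s), here 17.3%. An excess of 95% asks f to fall to 7.15%, lower than 77.7%, so this reckoning says no.

The forecast also says no, with a top of 16.5%, below this reckoning; reaching the level, it holds, needs “far higher conversion than the catalyst can deliver”.

The flask gives no and a top of 18.8%, with 34.4% of the substrates reacted at 20.0 h, so the forecast stands within its margin.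

    partner + free catalyst + left-handed substrate → free catalyst + left-handed product (k = 2.00 M⁻² s⁻¹)
    partner + free catalyst → spent catalyst B (k = 4.70 × 10⁻⁵ M⁻¹ s⁻¹)
    partner + free catalyst + right-handed substrate → free catalyst + right-handed product (k = 0.790 M⁻² s⁻¹)
    free catalyst + impurity → spent catalyst A (k = 280 M⁻¹ s⁻¹)
    free catalyst + added ligand ⇌ idle complex (K = 31000 M⁻¹, k = 0.0740 M⁻¹ s⁻¹)

The right-handed substrate's half-life by its own step is 28 h at 2.84 h but 11 d at 20.0 h, and the left-handed substrate's is then 100 h, both longer than the 20 h allowed. The flask keeps 78% of its right-handed charge at 20.0 h, and s turns that into 17.1%, against the computed 18.8%. A second flask, like this one but with 2.00 equiv of partner, keeps 49% at the same time, for which s gives 45.9%; its computed top is 49.9%.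

The data are calculated for substances that don't exist; the scatter is artificial.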